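**Strategy.** The route rests on the C3–C4 disconnection of ring A. In the target, the C3 carbinol sits beside quaternary C4, which carries CH3 and the oxygenated C24 on the face of the C10 methyl; this array is the imprint of a Claisen rearrangement between an endocyclic enol ether (O–C24=C4) and an (E)-benzyloxyvinyl group on C1. The precursor is therefore a dihydropyran fused to ring B across C5–C10 (C9 masked as a dioxolane) with the alkenyl group axial at C1. Heating it makes the C3–C4 bond, cuts O–C1, closes carbocyclic ring A, sets C3 and C4 together and frees the C24 aldehyde. Ring B (C8=C12, C11–OAr) is finished from the C9 ketone.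

Key step: step 13

Remarks on the chemistry:
- Drimane locants are used throughout (C11 on C9, C12 on C8, C24 on C4).
- C4 is a stereocentre without consequence in 6–10 and 15–20 because it becomes trigonal in 21. These compounds are carried as C4 epimers and their SMILES leave C4 undefined (in 19 and 20 also C24, in 15 also C1).
- C24 is stored as a Weinreb amide until step 11, so that no oxidation has to be run in the presence of the acid- and oxidant-sensitive (E)-alkoxyallyl alcohol.
- The C9 dioxolane is exchanged for the diol acetonide in one transketalisation (step 15), which avoids having to hydrolyse one acetal beside another.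

Step 1
Reactants: 1 2-methylcyclohex-2-en-1-one; 2 isopropenylmagnesium bromide
Product: 4 (2S,3R)-2-(hydroxymethyl)-2-methyl-3-(prop-1-en-2-yl)cyclohexan-1-one, via bromomagnesium enolate 3 (not isolated)
Conditions: Cu(OTf)2 (3 mol %), chiral imidazolinium NHC precursor (4 mol %, enantiomer giving 3R), Et2O, −30 °C; then CH2O (monomeric, THF), −78 → −40 °C; H2O
Reagents that add atoms: formaldehyde, C=O
Why: Cu-catalysed asymmetric conjugate addition of the Grignard reagent to the α-substituted enone fixes C5 under ligand control, and enolate 3 then undergoes an aldol reaction with formaldehyde on the face opposite to the new isopropenyl group, which fixes quaternary C10 with CH2OH trans to that group.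

Step 2
Reactants: 4
Product: 5 [(6S,7R)-6-methyl-7-(prop-1-en-2-yl)-1,4-dioxaspiro[4.5]decan-6-yl]methanol
Conditions: HOCH2CH2OH, HC(OEt)3, TsOH·H2O (cat.), rt; aq. NaHCO3
Reagents that add atoms: ethylene glycol, OCCO
Why: Acid-catalysed ketalisation with the orthoformate as water scavenger masks the C9 ketone under conditions mild enough to spare the isopropenyl group and the β-hydroxy ketone array, and no stereocentre is touched.

Step 3
Reactants: 5
Product: 7 2-[(6S,7R)-6-(hydroxymethyl)-6-methyl-1,4-dioxaspiro[4.5]decan-7-yl]propan-1-ol (C4 epimers), via bis(9-BBN) adduct 6 (not isolated)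
Conditions: 9-BBN (2.5 equiv), THF, 0 °C → rt; then NaOH, H2O2, 0 °C
Reagents that add atoms: hydrogen peroxide, OO
Why: Hydroboration–oxidation places boron on the terminal carbon of the 1,1-disubstituted alkene (anti-Markovnikov) and gives the C24 primary alcohol; the new C4 centre forms as an epimer mixture that converges in step 12.

Step 4
Reactants: 7
Product: 8 trans-fused δ-lactone on ring B (C24 carbonyl, ring oxygen on C1H2, C9 dioxolane, C4 epimers)
Conditions: TEMPO (0.2 equiv), PhI(OAc)2 (2.5 equiv), CH2Cl2, rt
Reagents that add atoms: none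
Why: Nitroxyl-catalysed oxidative lactonisation, in which the oxoammonium ion oxidises the less hindered C24 alcohol in preference to the neopentyl C1 alcohol, the aldehyde closes to the six-membered lactol and this is oxidised on to the lactone.

Step 5
Reactants: 8
Product: 9 N-methoxy-N-methyl-2-[(6S,7R)-6-(hydroxymethyl)-6-methyl-1,4-dioxaspiro[4.5]decan-7-yl]propanamide (C4 epimers)
Conditions: MeNH(OMe)·HCl (3 equiv), Me3Al (3 equiv), CH2Cl2, 0 °C → rt; aq. potassium sodium tartrate
Reagents that add atoms: N,O-dimethylhydroxylamine hydrochloride, CNOC.Cl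
Why: Aminolysis of the lactone by the dimethylaluminium amide (Weinreb amide formation) opens the ring, stores C24 at the acid oxidation level and releases the C1 alcohol.

Step 6
Reactants: 9
Product: 10 2-[(6S,7R)-6-formyl-6-methyl-1,4-dioxaspiro[4.5]decan-7-yl]-N-methoxy-N-methylpropanamide (C4 epimers)
Conditions: Dess–Martin periodinane, NaHCO3, CH2Cl2, 0 °C → rt
Reagents that add atoms: none
Why: Dess–Martin oxidation of the neopentyl primary alcohol gives the non-enolisable C1 aldehyde without affecting amide or ketal.

Step 7
Reactants: 11 trichloroethylene; 12 benzyl alcohol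
Product: 13 benzyl (E)-1,2-dichlorovinyl ether
Conditions: KH (1.1 equiv), THF, 0 °C; then 11, −50 °C → rt
Reagents that add atoms: none
Why: Base-induced loss of HCl from trichloroethylene gives dichloroacetylene, to which the benzyl alkoxide adds in an anti sense (addition–elimination synthesis of a 1,2-dichlorovinyl ether).

Step 8
Reactants: 10; 13
Product: 15 2-{(6S,7R)-6-[3-(benzyloxy)-1-hydroxyprop-2-yn-1-yl]-6-methyl-1,4-dioxaspiro[4.5]decan-7-yl}-N-methoxy-N-methylpropanamide (C1 and C4 epimers), via lithium benzyloxyacetylide 14 (not isolated)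
Conditions: 13 (1.5 equiv), n-BuLi (3.1 equiv), THF, −78 → −40 °C; then 10, −78 °C; pH 7 buffer, kept below rt
Reagents that add atoms: none
Why: Dehydrochlorination and chlorine–lithium exchange of 13 give the lithium alkoxyacetylide, whose 1,2-addition to the aldehyde at −78 °C is much faster than attack on the Weinreb amide; C1 forms unselectively and is corrected in steps 9 and 10.

Step 9
Reactants: 15
Product: 16 2-{(6S,7R)-6-[3-(benzyloxy)prop-2-ynoyl]-6-methyl-1,4-dioxaspiro[4.5]decan-7-yl}-N-methoxy-N-methylpropanamide (C4 epimers)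
Conditions: Dess–Martin periodinane, NaHCO3, CH2Cl2, 0 °C
Reagents that add atoms: none
Why: Buffered Dess–Martin oxidation converts both C1 epimers into one alkynyl ketone, the substrate for a reagent-controlled reduction.

Step 10
Reactants: 16
Product: 17 2-{(6S,7R)-6-[(1S)-3-(benzyloxy)-1-hydroxyprop-2-yn-1-yl]-6-methyl-1,4-dioxaspiro[4.5]decan-7-yl}-N-methoxy-N-methylpropanamide (C4 epimers)
Conditions: (R)-2-methyl-CBS-oxazaborolidine (0.5 equiv), BH3·SMe2 (1.2 equiv), THF, −40 °C; MeOH, then H2O
Reagents that add atoms: none
Why: Corey–Bakshi–Shibata reduction in which the slim alkynyl group acts as the small substituent and quaternary C10 as the large one, so that the (R)-oxazaborolidine should deliver hydride to the face that gives the (1S)-carbinol.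

Step 11
Reactants: 17
Product: 19 ring-B-fused lactol (2-hydroxytetrahydropyran: ring O between C24 and C1, C1 bearing the (E)-2-(benzyloxy)vinyl group anti to the C10 methyl, C9 dioxolane; C4 and C24 epimers), via open-chain hydroxy aldehyde 18 (not isolated)
Conditions: LiAlH4 (3 equiv), THF, −20 → 0 °C; aq. potassium sodium tartrate, 0 °C
Reagents that add atoms: none
Why: Alkoxide-directed trans-hydroalumination of the propargylic alcohol (hydride to C2, aluminium on C3) gives the (E)-enol ether after protonation, while the Weinreb amide is reduced only to its chelated hemiaminal, which releases the C24 aldehyde on work-up to be captured by C1–OH as the six-membered lactol.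

Step 12
Reactants: 19
Product: 21 ring-B-fused 5-methyl-3,4-dihydro-2H-pyran (enol ether C24=C4, ring O on C1; (1S) C1 carrying the (E)-2-(benzyloxy)vinyl group anti to the C10 methyl; C5–H and C10–CH3 anti; C9 dioxolane), via lactol mesylate 20 (not isolated)
Conditions: MsCl (1.5 equiv), Et3N (5 equiv), CH2Cl2, −20 °C → reflux; purification on Et3N-treated silica
Reagents that add atoms: none
Why: Lactol dehydration, in which the anomeric mesylate ionises to the oxocarbenium ion and Et3N removes H4 (E1-type elimination), gives the endocyclic enol ether from either C4 epimer under basic conditions that spare the alkoxyallyl ether.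

Step 13
Reactants: 21
Product: 22 ring A cyclohexene (C1=C2) with C3 benzyloxy and C4 formyl groups both cis to the C10 methyl, C4 methyl trans, C9 dioxolane
Conditions: PhMe (0.02 M, degassed), Et3N (0.1 equiv), base-washed sealed tube, 200 °C
Reagents that add atoms: none
Why: A thermal [3,3]-sigmatropic (Claisen) shift of the allyl vinyl ether C3=C2–C1–O–C24=C4 forms the C3–C4 σ bond as O–C1 breaks, leaving the C24 aldehyde and the C1=C2 double bond. The closest known reaction type is the Claisen rearrangement of 2-alkenyl-3,4-dihydro-2H-pyrans to cyclohex-3-ene-1-carbaldehydes. Ring A closes in a concerted, suprafacial six-centre mode through a boat transition state, the only one available when the termini C1 and C4 are tied by the C10–C5 bridge, so that the reacting atoms and this tether resemble a bicyclo[2.2.2]octadiene with C1 and C4 at the bridgehead positions. C4 is controlled by C1: the alkenyl group stands axial on the pyran face opposite to the C10 methyl and bonds to that face of C4, so that C24 ends axial and cis to the C10 methyl; C3 is controlled by the (E) geometry of the benzyloxyvinyl unit, which leaves OBn in an equatorial site on the same face as the formyl carbon. The step needs the concerted pathway to win over heterolysis of the doubly activated C1–O bond, and a non-polar solvent, high dilution, the amine and base-washed glass are chosen to secure this.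

Step 14
Reactants: 22
Product: 24 diol (C3–OH and C24H2OH cis to the C10 methyl, ring A saturated, C9 dioxolane), via benzyl ether alcohol 23 (not isolated)
Conditions: NaBH4, EtOH, 0 °C; then Pd(OH)2/C, H2 (3 atm), rt
Reagents that add atoms: none
Why: Hydride reduction of the hindered C24 aldehyde is followed in the same flask by catalytic hydrogenation, which saturates the cis-disubstituted C1=C2 bond faster than any allylic C–O cleavage and then removes the benzyl group by hydrogenolysis, leaving C3 and C4 untouched.

Step 15
Reactants: 24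
Product: 25 C9 ketone with C3–O and C24–O joined as the isopropylidene acetal
Conditions: acetone, Me2C(OMe)2 (2 equiv), TsOH·H2O (cat.), rt → 40 °C; Et3N
Reagents that add atoms: 2,2-dimethoxypropane, COC(C)(C)OC
Why: Acid-catalysed transketalisation in acetone passes the ethylene glycol unit from C9 to the solvent while the cis 1,3-diol is closed to its six-membered acetonide, which frees the ketone and protects both hydroxyl groups in one operation.

Step 16
Reactants: 25
Product: 26 C9 enol triflate (C8=C9) of 25
Conditions: KN(SiMe3)2, THF, −78 °C; PhNTf2, −78 → 0 °C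
Reagents that add atoms: N-phenylbis(trifluoromethanesulfonimide), O=S(=O)(N(c1ccccc1)S(=O)(=O)C(F)(F)F)C(F)(F)F
Why: Enolate O-sulfonylation gives a single enol triflate because the ketone can enolise only towards C8, C10 being quaternary.

Step 17
Reactants: 26
Product: 27 methyl ester (C11) on C9 of the C8=C9 alkene, acetonide retained
Conditions: Pd(OAc)2 (5 mol %), PPh3 (10 mol %), CO (1 atm), MeOH, Et3N, DMF, 50 °C
Reagents that add atoms: carbon monoxide, [C-]#[O+]; methanol, CO
Why: Palladium-catalysed methoxycarbonylation of the vinyl triflate (oxidative addition to zerovalent palladium, CO insertion, methanolysis) installs C11 on C9.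

Step 18
Reactants: 27
Product: 28 C11 allylic alcohol (C8=C9)
Conditions: i-Bu2AlH (2.5 equiv), CH2Cl2, −78 °C; aq. potassium sodium tartrate
Reagents that add atoms: none
Why: 1,2-Reduction of the conjugated ester by the aluminium hydride gives the allylic alcohol and leaves the acetonide intact.

Step 19
Reactants: 28
Product: 29 C11 tert-butyldimethylsilyl ether of 28
Conditions: t-BuMe2SiCl, imidazole, DMF, rt
Reagents that add atoms: tert-butyldimethylsilyl chloride, CC(C)(C)[Si](C)(C)Cl
Why: Silylation turns C11–O into a poor leaving group, so that it survives the β-oxy ketone of step 21 and the ylide of step 22.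

Step 20
Reactants: 29
Product: 31 C8 secondary alcohol (C8–OH and C9–H trans to the C10 methyl, C11H2OTBS cis to it), via C8 alkylborane 30 (not isolated)
Conditions: BH3·THF (3 equiv), THF, 0 °C → rt; then NaOH, H2O2, 0 °C
Reagents that add atoms: hydrogen peroxide, OO
Why: Hydroboration–oxidation of the trisubstituted alkene puts boron on the less substituted C8 and hydrogen on C9 in a syn addition from the face opposite to the axial C10 methyl, which sets C9 (C11 cis to the C10 methyl) and the transient C8 carbinol.

Step 21
Reactants: 31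
Product: 32 C8 ketone
Conditions: Dess–Martin periodinane, NaHCO3, CH2Cl2, rt
Reagents that add atoms: none
Why: Dess–Martin oxidation gives the ketone under non-basic conditions that leave the adjacent C9 centre and the β-silyloxy group alone.

Step 22
Reactants: 32
Product: 33 exocyclic alkene C8=C12 with C11–OTBS and acetonide
Conditions: Ph3PCH3Br, KOt-Bu, PhMe, rt → 60 °C
Reagents that add atoms: methyltriphenylphosphonium bromide, C[P+](c1ccccc1)(c1ccccc1)c1ccccc1.[Br-]
Why: Wittig methylenation builds the C8=C12 bond, the non-stabilised ylide adding to the ketone faster than it enolises it towards C9.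

Step 23
Reactants: 33
Product: 34 C11 primary alcohol (acetonide-protected 8(12)-ene)
Conditions: Bu4NF, THF, rt
Reagents that add atoms: none
Why: Fluoride-induced desilylation frees the C11 alcohol and leaves acetonide and alkene untouched.

Step 24
Reactants: 34; 35 umbelliferone
Product: 36 3,24-O-isopropylidene derivative of the target
Conditions: PPh3, DIAD, THF, 0 °C → rt
Reagents that add atoms: none
Why: Mitsunobu etherification, in which the acidic 7-hydroxyl group of the coumarin displaces the activated primary C11 alcohol (SN2 at a CH2 group, no stereocentre involved).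

Step 25
Reactants: 36
Product: 37 7-{[(1R,4aS,5R,6R,8aR)-6-hydroxy-5-(hydroxymethyl)-5,8a-dimethyl-2-methylidenedecahydronaphthalen-1-yl]methoxy}-2H-chromen-2-one (CNP0149624.1)
Conditions: AcOH/H2O (4:1), THF, rt
Reagents that add atoms: none
Why: Mild acid hydrolysis of the isopropylidene acetal releases the C3 and C24 hydroxyl groups without isomerising the exocyclic alkene or opening the lactone.

**Compound list**

1 | 2-methylcyclohex-2-en-1-one | CC1=CCCCC1=O | starting material
2 | isopropenylmagnesium bromide | CC(=C)[Mg]Br | starting material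
3 | bromomagnesium (3R)-2-methyl-3-(prop-1-en-2-yl)cyclohex-1-en-1-olate | C=C(C)[C@H]1CCCC(O[Mg]Br)=C1C | intermediate
4 | (2S,3R)-2-(hydroxymethyl)-2-methyl-3-(prop-1-en-2-yl)cyclohexan-1-one | O=C1CCC[C@H](C(C)=C)[C@@]1(C)CO | intermediate
5 | [(6S,7R)-6-methyl-7-(prop-1-en-2-yl)-1,4-dioxaspiro[4.5]decan-6-yl]methanol | C1CC[C@H](C(C)=C)[C@@](C)(CO)C12OCCO2 | intermediate
6 | bis(9-BBN) adduct of 5 (B-alkyl at C24, O-boryl at C1, C4 epimers) | C1CC[C@H](C(C)CB2C3CCCC2CCC3)[C@@](C)(COB2C3CCCC2CCC3)C12OCCO2 | intermediate
7 | 2-[(6S,7R)-6-(hydroxymethyl)-6-methyl-1,4-dioxaspiro[4.5]decan-7-yl]propan-1-ol (C4 epimers) | C1CC[C@H](C(C)CO)[C@@](C)(CO)C12OCCO2 | intermediate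
8 | trans-fused δ-lactone on ring B (C24 carbonyl, ring O on C1H2, C9 dioxolane, C4 epimers) | C1CC[C@@H]2C(C)C(=O)OC[C@@]2(C)C13OCCO3 | intermediate
9 | N-methoxy-N-methyl-2-[(6S,7R)-6-(hydroxymethyl)-6-methyl-1,4-dioxaspiro[4.5]decan-7-yl]propanamide (C4 epimers) | C1CC[C@H](C(C)C(=O)N(C)OC)[C@@](C)(CO)C12OCCO2 | intermediate
10 | 2-[(6S,7R)-6-formyl-6-methyl-1,4-dioxaspiro[4.5]decan-7-yl]-N-methoxy-N-methylpropanamide (C4 epimers) | C1CC[C@H](C(C)C(=O)N(C)OC)[C@@](C)(C=O)C12OCCO2 | intermediate
11 | trichloroethylene | ClC=C(Cl)Cl | starting material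
12 | benzyl alcohol | OCc1ccccc1 | starting material
13 | benzyl (E)-1,2-dichlorovinyl ether | Cl/C=C(Cl)\OCc1ccccc1 | intermediate
14 | lithium benzyloxyacetylide | [Li]C#COCc1ccccc1 | intermediate
15 | 2-{(6S,7R)-6-[3-(benzyloxy)-1-hydroxyprop-2-yn-1-yl]-6-methyl-1,4-dioxaspiro[4.5]decan-7-yl}-N-methoxy-N-methylpropanamide (C1 and C4 epimers) | C1CC[C@H](C(C)C(=O)N(C)OC)[C@@](C)(C(O)C#COCc3ccccc3)C12OCCO2 | intermediate
16 | 2-{(6S,7R)-6-[3-(benzyloxy)prop-2-ynoyl]-6-methyl-1,4-dioxaspiro[4.5]decan-7-yl}-N-methoxy-N-methylpropanamide (C4 epimers) | C1CC[C@H](C(C)C(=O)N(C)OC)[C@@](C)(C(=O)C#COCc3ccccc3)C12OCCO2 | intermediate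
17 | 2-{(6S,7R)-6-[(1S)-3-(benzyloxy)-1-hydroxyprop-2-yn-1-yl]-6-methyl-1,4-dioxaspiro[4.5]decan-7-yl}-N-methoxy-N-methylpropanamide (C4 epimers) | C1CC[C@H](C(C)C(=O)N(C)OC)[C@@](C)([C@@H](O)C#COCc3ccccc3)C12OCCO2 | intermediate
18 | 2-{(6S,7R)-6-[(1S,2E)-3-(benzyloxy)-1-hydroxyprop-2-en-1-yl]-6-methyl-1,4-dioxaspiro[4.5]decan-7-yl}propanal (C4 epimers) | C1CC[C@H](C(C)C=O)[C@@](C)([C@@H](O)/C=C/OCc3ccccc3)C12OCCO2 | intermediate
19 | ring-B-fused lactol (C24 hemiacetal, ring O on C1, (1S) C1 with (E)-2-(benzyloxy)vinyl group, C9 dioxolane; C4 and C24 epimers) | C1CC[C@@H]2C(C)C(O)O[C@@H](/C=C/OCc4ccccc4)[C@@]2(C)C13OCCO3 | intermediate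
20 | C24 methanesulfonate of lactol 19 | C1CC[C@@H]2C(C)C(OS(C)(=O)=O)O[C@@H](/C=C/OCc4ccccc4)[C@@]2(C)C13OCCO3 | intermediate
21 | ring-B-fused 2-[(E)-2-(benzyloxy)vinyl]-5-methyl-3,4-dihydro-2H-pyran (enol ether C24=C4, alkenyl at (1S) C1 anti to the C10 methyl, C9 dioxolane) | C1CC[C@@H]2C(C)=CO[C@@H](/C=C/OCc4ccccc4)[C@@]2(C)C13OCCO3 | intermediate
22 | ring A cyclohexene (C1=C2) with C3–OBn and C4–CHO cis to the C10 methyl, C9 dioxolane | C1CC[C@@H]2[C@](C)(C=O)[C@H](OCc4ccccc4)C=C[C@@]2(C)C13OCCO3 | intermediate
23 | C24 primary alcohol of 22 (C3–OBn, C1=C2, C9 dioxolane) | C1CC[C@@H]2[C@](C)(CO)[C@H](OCc4ccccc4)C=C[C@@]2(C)C13OCCO3 | intermediate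
24 | C3,C24-diol with saturated ring A and C9 dioxolane | C1CC[C@@H]2[C@](C)(CO)[C@H](O)CC[C@@]2(C)C13OCCO3 | intermediate
25 | C9 ketone, 3,24-O-isopropylidene acetal | C1CC[C@@H]2[C@](C)(COC3(C)C)[C@H](O3)CC[C@@]2(C)C1=O | intermediate
26 | C9 enol triflate (C8=C9), 3,24-O-isopropylidene acetal | FC(F)(F)S(=O)(=O)OC1=CCC[C@@H]2[C@](C)(COC3(C)C)[C@H](O3)CC[C@@]12C | intermediate
27 | C9 methyl ester (C11) of the C8=C9 alkene, acetonide | COC(=O)C1=CCC[C@@H]2[C@](C)(COC3(C)C)[C@H](O3)CC[C@@]12C | intermediate
28 | C11 allylic alcohol (C8=C9), acetonide | OCC1=CCC[C@@H]2[C@](C)(COC3(C)C)[C@H](O3)CC[C@@]12C | intermediate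
29 | C11 tert-butyldimethylsilyl ether of 28 | CC(C)(C)[Si](C)(C)OCC1=CCC[C@@H]2[C@](C)(COC3(C)C)[C@H](O3)CC[C@@]12C | intermediate
30 | C8 alkylborane (BH2 on C8 and H on C9, both trans to the C10 methyl) | B[C@H]1CC[C@@H]2[C@](C)(COC3(C)C)[C@H](O3)CC[C@@]2(C)[C@@H]1CO[Si](C)(C)C(C)(C)C | intermediate
31 | C8 alcohol (C8–OH and C9–H trans to the C10 methyl, C11H2OTBS cis), acetonide | O[C@H]1CC[C@@H]2[C@](C)(COC3(C)C)[C@H](O3)CC[C@@]2(C)[C@@H]1CO[Si](C)(C)C(C)(C)C | intermediate
32 | C8 ketone with C11H2OTBS on C9, acetonide | O=C1CC[C@@H]2[C@](C)(COC3(C)C)[C@H](O3)CC[C@@]2(C)[C@@H]1CO[Si](C)(C)C(C)(C)C | intermediate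
33 | C8=C12 exocyclic alkene with C11H2OTBS, acetonide | C=C1CC[C@@H]2[C@](C)(COC3(C)C)[C@H](O3)CC[C@@]2(C)[C@@H]1CO[Si](C)(C)C(C)(C)C | intermediate
34 | C11 primary alcohol of the 8(12)-ene, acetonide | C=C1CC[C@@H]2[C@](C)(COC3(C)C)[C@H](O3)CC[C@@]2(C)[C@@H]1CO | intermediate
35 | umbelliferone (7-hydroxy-2H-chromen-2-one) | O=c1ccc2ccc(O)cc2o1 | starting material
36 | 3,24-O-isopropylidene acetal of the target | C=C1CC[C@@H]2[C@](C)(COC3(C)C)[C@H](O3)CC[C@@]2(C)[C@@H]1COc1ccc2ccc(=O)oc2c1 | intermediate
37 | 7-{[(1R,4aS,5R,6R,8aR)-6-hydroxy-5-(hydroxymethyl)-5,8a-dimethyl-2-methylidenedecahydronaphthalen-1-yl]methoxy}-2H-chromen-2-one | C=C1CC[C@@H]2[C@](C)(CO)[C@H](O)CC[C@@]2(C)[C@@H]1COc1ccc2ccc(=O)oc2c1 | target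

**Totals**

Total step count: 25 (24 in the main line and 1 for reagent 13).
Longest linear sequence: 24 steps (1 to 37 through steps 1–6 and 8–25).

**Steps most likely to fail**

Step 13. The boat transition state has to carry ring B trans-fused across the C5–C10 bridge and a ketal oxygen on C9 syn to the alkenyl bridge. The concerted shift may therefore be slower than ionisation of the C1–O bond or thermal breakdown of the benzyl enol ether, with loss of material or of stereochemical fidelity at C3 and C4. The fallback is the ester-enolate variant of the same bond construction, which runs far below 200 °C. It sets out from lactol 19, which is oxidised with Pr4N[RuO4] (cat.) and N-methylmorpholine N-oxide to the (E)-alkenyl δ-lactone F1. LiN(i-Pr)2 and t-BuMe2SiCl in THF at −78 °C give the cyclic silyl ketene acetal F2, which on warming in PhMe (80–110 °C) should undergo the Ireland–Claisen ring contraction through the same boat to the ring A silyl ester F3 (C24 carboxyl and C3–OBn cis to the C10 methyl). LiAlH4 in THF reduces F3 to alcohol 23, which rejoins step 14 at its hydrogenation stage.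

Step 11. The amide-derived hemiaminal may be reduced further before the slower hydroalumination of the electron-rich alkyne is complete, or the alkyne may stay partly unreduced when the mixture is kept cold enough to protect the hemiaminal. The fallback is full reduction followed by selective re-oxidation. It sets out from 17, which is treated with excess LiAlH4 in THF at rt until both groups are reduced, giving the (E)-enol ether diol F4. Aerobic oxidation with Cu(MeCN)4OTf, 2,2'-bipyridine, TEMPO and N-methylimidazole in MeCN, a system that oxidises unhindered primary alcohols and leaves secondary ones, should convert the C24 alcohol into the aldehyde, which closes to lactol 19.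

Step 1. Facial discrimination at C5 may be insufficient with an alkenyl Grignard reagent on the α-substituted enone, leaving material of low enantiomeric purity. The fallback is resolution in place of asymmetric catalysis. It sets out from 1 and 2, which are combined with CuBr·SMe2 (cat.) without ligand, the enolate being trapped with formaldehyde as before, to give the racemic trans hydroxy ketone F5. Esterification with (S)-2-methoxy-2-phenylacetic acid (DCC, DMAP cat.) gives two diastereomeric esters that are separated by chromatography. The (2S,3R) ester F6 is cleaved with K2CO3 in MeOH at 0 °C to return 4.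

**Further compounds**

F1 | step 13 | ring-B-fused δ-lactone (C24 carbonyl, ring O on (1S) C1 bearing the (E)-2-(benzyloxy)vinyl group, C9 dioxolane, C4 epimers) | C1CC[C@@H]2C(C)C(=O)O[C@@H](/C=C/OCc4ccccc4)[C@@]2(C)C13OCCO3
F2 | step 13 | cyclic tert-butyldimethylsilyl ketene acetal of F1 (C24(OSi)=C4) | C1CC[C@@H]2C(C)=C(O[Si](C)(C)C(C)(C)C)O[C@@H](/C=C/OCc4ccccc4)[C@@]2(C)C13OCCO3
F3 | step 13 | ring A cyclohexene tert-butyldimethylsilyl ester (C24 carboxyl and C3–OBn cis to the C10 methyl, C1=C2, C9 dioxolane) | C1CC[C@@H]2[C@](C)(C(=O)O[Si](C)(C)C(C)(C)C)[C@H](OCc4ccccc4)C=C[C@@]2(C)C13OCCO3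
F4 | step 11 | (1S,2E)-enol ether diol (C1–OH and C24H2OH, C9 dioxolane, C4 epimers) | C1CC[C@H](C(C)CO)[C@@](C)([C@@H](O)/C=C/OCc3ccccc3)C12OCCO2
F5 | step 1 | racemic trans-2-(hydroxymethyl)-2-methyl-3-(prop-1-en-2-yl)cyclohexan-1-one | O=C1CCC[C@H](C(C)=C)[C@@]1(C)CO.O=C1CCC[C@@H](C(C)=C)[C@]1(C)CO
F6 | step 1 | (S)-2-methoxy-2-phenylacetate ester of 4 | O=C1CCC[C@H](C(C)=C)[C@@]1(C)COC(=O)[C@@H](OC)c1ccccc1
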